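**Retrosynthetic overview**
- Target ⇒ C8–C3′ and C7–OAc are made in one three-component operation. This is an oxidative anti carbo-acetoxylation of (E)-methylisoeugenol by the phenoxenium/oxocarbenium ion of 2-allyl-4,5-dimethoxyphenol, with acetate supplied by PhI(OAc)2. It mirrors the propenylbenzene + allylphenol oxidative coupling assumed for 8.3′-neolignans.
- All three stereocentres (C3′, C8, C7) are set in that operation under a chiral counter-anion.
- Rings: both six-membered rings are bought as arenes, and the dienone ring arises by dearomatisation. The only ring closed on the way is the five-membered 7.O.4′ oxonium ring (the hydrobenzofuranoid branch of the biogenesis). It forms right after the C8–C3′ bond and is opened again at C7 by acetate.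
- 2-Allyl-4,5-dimethoxyphenol ⇒ aromatic Claisen rearrangement ⇒ allyl aryl ether ⇒ 3,4-dimethoxyphenol + allyl bromide.

Assumption: neolignan numbering is used (C7–C9 = propyl chain; C1′ carries the allyl group, C3′ is the quaternary carbon, C6′ the carbonyl); the sense of induction of the chiral acid in step 3 cannot be predicted, so the catalyst enantiomer that delivers 10 is identified from the first run.

**Step 1**
Reactants: 1 3,4-dimethoxyphenol; 2 allyl bromide
Product: 3 4-(allyloxy)-1,2-dimethoxybenzene
Conditions: K2CO3 (1.5 equiv), acetone, reflux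
Reagents that add atoms: none
Why: Williamson ether synthesis; the phenoxide displaces bromide from the unhindered allylic carbon (SN2), acetone favours O- over C-allylation, and no stereocentre is formed.

**Step 2**
Reactants: 3 4-(allyloxy)-1,2-dimethoxybenzene
Product: 5 2-allyl-4,5-dimethoxyphenol, via ortho-dienone 4 (not isolated)
Conditions: PhNEt2, 190 °C, N2
Reagents that add atoms: none
Why: Aromatic Claisen [3,3]-sigmatropic rearrangement; the allyl group goes to the less hindered ortho carbon (para to the 3-OMe), dienone 4 tautomerises to the phenol, and no stereocentre persists.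

**Step 3**
Reactants: 5 2-allyl-4,5-dimethoxyphenol; 6 (E)-methylisoeugenol [(E)-1,2-dimethoxy-4-(prop-1-enyl)benzene]
Product: 10 (1R,2R)-1-(3,4-dimethoxyphenyl)-2-[(1R)-1,2-dimethoxy-4-oxo-5-(prop-2-enyl)cyclohexa-2,5-dien-1-yl]propyl acetate = target (7R,8R,3′R), via acetoxy ketal 7 (not isolated), via oxocarbenium ion 8 (not isolated), via bridged methyloxonium ion 9 (not isolated)
Conditions: PhI(OAc)2 (1.0 equiv), 4 Å MS, CH2Cl2, −40 °C, 30 min; then 6 (1.5 equiv), IDPi (confined BINOL-derived N-triflyl imidodiphosphorimidate, 5 mol %; enantiomer chosen for the configuration of 10), −78 °C; Et3N quench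
Reagents that add atoms: (diacetoxyiodo)benzene, CC(=O)OI(OC(C)=O)c1ccccc1
Why: Proposed new method: two-electron phenolic oxidation (PIDA dearomatisation) turns 5 into acetoxy ketal 7, which only the strong confined acid re-ionises at −78 °C to the contact ion pair of oxocarbenium ion 8; the nucleophilic C8 of 6 then attacks the MeO-bearing C3′, which carries most of the charge (C1′ and C5′ are α to the carbonyl), just as π-nucleophiles attack the ketal carbon of enone-ketal-derived oxocarbenium ions and the alkoxy-bearing carbon of oxidised 2-alkoxynaphthols, with H-8 over the ring, Me-9 outside and C7 next to the 4′-OMe, which gives the like (8R,3′R) pair and lets that OMe close the trans-oxonium ring 9; AcOH opens 9 at the p-alkoxybenzylic C7 with inversion (net anti carbo-acetoxylation of the E-alkene, hence 7R) and so gives the C3′ adduct an irreversible exit that is missing in the acetate-free Büchi quinone-ketal/propenylbenzene cycloaddition, where the C1′ adduct wins by ring closure; the face of 8 that is attacked, and thus the absolute configuration, is fixed by the chiral counter-anion (asymmetric counteranion-directed catalysis); closest known reaction types are Büchi-type and PIDA-mediated phenol–styrene cation–olefin couplings, chiral-acid ionisation of quinone (imine) ketals, and the confined-acid-catalysed asymmetric intermolecular Prins reaction of styrenes.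

**Compound list**
1 | 3,4-dimethoxyphenol | COc1ccc(O)cc1OC | starting material
2 | allyl bromide | C=CCBr | starting material
3 | 4-(allyloxy)-1,2-dimethoxybenzene | C=CCOc1ccc(OC)c(OC)c1 | intermediate
4 | 6-allyl-3,4-dimethoxycyclohexa-2,4-dien-1-one (racemic, transient Claisen dienone) | O=C1C=C(OC)C(OC)=CC1CC=C | intermediate
5 | 2-allyl-4,5-dimethoxyphenol | C=CCc1cc(OC)c(OC)cc1O | intermediate
6 | (E)-methylisoeugenol | C/C=C/c1ccc(OC)c(OC)c1 | starting material
7 | 5-allyl-1,2-dimethoxy-4-oxocyclohexa-2,5-dien-1-yl acetate (racemic mixed acetoxy ketal) | C=CCC1=CC(OC)(OC(C)=O)C(OC)=CC1=O | intermediate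
8 | (5-allyl-2-methoxy-4-oxocyclohexa-2,5-dien-1-ylidene)(methyl)oxonium, the phenoxenium/oxocarbenium ion paired with the IDPi anion | C=CCC1=CC(=[O+]C)C(OC)=CC1=O | intermediate
9 | (2S,3R,3aR)-5-allyl-2-(3,4-dimethoxyphenyl)-3a-methoxy-1,3-dimethyl-6-oxo-2,3,3a,6-tetrahydrobenzofuran-1-ium (aryl and methyl trans, methyl and 3a-OMe cis) | C=CCC1=C[C@@]2(OC)[C@H](C)[C@@H](c3ccc(OC)c(OC)c3)[O+](C)C2=CC1=O | intermediate
10 | (1R,2R)-1-(3,4-dimethoxyphenyl)-2-[(1R)-1,2-dimethoxy-4-oxo-5-(prop-2-enyl)cyclohexa-2,5-dien-1-yl]propyl acetate (7R,8R,3′R) | C=CCC1=C[C@@](OC)([C@H](C)[C@@H](OC(C)=O)c2ccc(OC)c(OC)c2)C(OC)=CC1=O | target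

**Total step count:** 3. **Longest linear sequence:** 3 steps (1 → 3 → 5 → 10).

**Steps most likely to fail**

**Step 3 (highest risk).**
- Alkene 6 may attack the allyl-bearing C1′ of 8, as it does in the known acetate-free reaction. That would give 8.1′ bicyclo[3.2.1]octanoid or hydrobenzofuranoid products.
- Ion 9 may lose its O-methyl group instead of being opened at C7.
- The dr at C8/C3′ and the ee are not known.

The fallback gives up forming the C8–C3′ bond at the oxygen-bearing carbon. The bond is made on an aromatic ring instead, and the 3′-OMe is brought in last as the nucleophile, because para attack of methanol on a 4-alkylphenoxenium ion is reliable. The fallback sets out from allyl bromide 2 and comes back at 10. Compound 2 alkylates commercial 4-bromo-3-methoxyphenol (K2CO3, acetone) to 4-(allyloxy)-1-bromo-2-methoxybenzene F1. Magnesium in THF gives [4-(allyloxy)-2-methoxyphenyl]magnesium bromide F2. This is coupled with commercial racemic 2-bromo-1-(3,4-dimethoxyphenyl)propan-1-one in a nickel/bis(oxazoline)-catalysed stereoconvergent Kumada α-arylation at −60 °C, giving (S)-2-[4-(allyloxy)-2-methoxyphenyl]-1-(3,4-dimethoxyphenyl)propan-1-one F3. Catalyst-controlled Noyori–Ikariya transfer hydrogenation [(R,R)-TsDPEN–Ru, HCO2H/Et3N] gives (1R,2S)-2-[4-(allyloxy)-2-methoxyphenyl]-1-(3,4-dimethoxyphenyl)propan-1-ol F4; this works against the substrate's Felkin preference, and the C7 epimer is removed by chromatography. Ac2O/pyridine gives (1R,2S)-2-[4-(allyloxy)-2-methoxyphenyl]-1-(3,4-dimethoxyphenyl)propyl acetate F5. Aromatic Claisen rearrangement (PhNEt2, 180 °C) runs through the transient ortho-dienone F6 to (1R,2S)-2-(5-allyl-4-hydroxy-2-methoxyphenyl)-1-(3,4-dimethoxyphenyl)propyl acetate F7. PhI(OAc)2 in MeOH at 0 °C then adds methanol para to the phenol oxygen and gives 10. Facial selectivity is expected to be only moderate, so the diastereomers at C3′ are separated by chromatography.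

**Step 2.** The rearrangement may give some of the 2,3,4-substituted regioisomer, and the electron-rich phenol may decompose at 190 °C. The fallback replaces the sigmatropic C-allylation by halogenation and cross-coupling. It sets out from 1 and comes back at 5, bypassing 3 and 4. NBS in MeCN at 0 °C brominates 1 ortho to the OH and para to the 3-OMe to give 2-bromo-4,5-dimethoxyphenol F8. Suzuki–Miyaura allylation (allylboronic acid pinacol ester, Pd(dppf)Cl2, K2CO3, dioxane/H2O, 80 °C) then gives 5.

**Step 1 (low risk).** C-allylation or air oxidation of the electron-rich phenoxide could compete. The fallback uses neutral π-allyl chemistry instead of SN2: a Tsuji–Trost O-allylation of 1 with allyl methyl carbonate (Pd(PPh3)4, THF, rt). It sets out from 1 and comes back at 3, and it makes no new compound.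

**Further compounds**
F1 | step 3 | 4-(allyloxy)-1-bromo-2-methoxybenzene | C=CCOc1ccc(Br)c(OC)c1
F2 | step 3 | [4-(allyloxy)-2-methoxyphenyl]magnesium bromide | C=CCOc1ccc([Mg]Br)c(OC)c1
F3 | step 3 | (S)-2-[4-(allyloxy)-2-methoxyphenyl]-1-(3,4-dimethoxyphenyl)propan-1-one | C=CCOc1ccc([C@H](C)C(=O)c2ccc(OC)c(OC)c2)c(OC)c1
F4 | step 3 | (1R,2S)-2-[4-(allyloxy)-2-methoxyphenyl]-1-(3,4-dimethoxyphenyl)propan-1-ol | C=CCOc1ccc([C@H](C)[C@@H](O)c2ccc(OC)c(OC)c2)c(OC)c1
F5 | step 3 | (1R,2S)-2-[4-(allyloxy)-2-methoxyphenyl]-1-(3,4-dimethoxyphenyl)propyl acetate | C=CCOc1ccc([C@H](C)[C@@H](OC(C)=O)c2ccc(OC)c(OC)c2)c(OC)c1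
F6 | step 3 | (1R,2S)-2-(5-allyl-2-methoxy-4-oxocyclohexa-1,5-dien-1-yl)-1-(3,4-dimethoxyphenyl)propyl acetate (transient Claisen ortho-dienone, epimers at the allyl-bearing carbon) | O=C1C=C(OC)C([C@H](C)[C@@H](OC(C)=O)c2ccc(OC)c(OC)c2)=CC1CC=C
F7 | step 3 | (1R,2S)-2-(5-allyl-4-hydroxy-2-methoxyphenyl)-1-(3,4-dimethoxyphenyl)propyl acetate | C=CCc1cc([C@H](C)[C@@H](OC(C)=O)c2ccc(OC)c(OC)c2)c(OC)cc1O
F8 | step 2 | 2-bromo-4,5-dimethoxyphenol | COc1cc(O)c(Br)cc1OC
F0 | step 1 | none | none
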